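## Retrosynthetic overview

- **Feature:** ring A is a phloroglucinol. C6 carries the 3-hydroxy-3-methylbutyl chain between C5–OH and C7–OH, and the third oxygen, on C8a para to C6, is O1 of ring C. Unless that oxygen is told apart from the other two, the chain ends up at C8 as readily as at C6.
- **End game:** cleave two aryl silyl ethers and one benzyl ether under non-acidic conditions. The C3–OH comes from epoxidation of the C2=C3 bond of a flavone.
- **Ring C (with ring B attached):** carbonylative annulation of an o-iodophenol (iodine on C4a, OH = O1) with 4-benzyloxyphenylacetylene and CO forms C4a–C4, C4–C3 and O1–C2.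
- **Ring A:** a Danheiser benzannulation joins 3-(benzyloxy)cyclobutenone to a triisopropylsiloxyalkyne that carries the chain as a 3-methylbut-3-enyl group. It delivers the three oxygens as OH, OSi(iPr)3 and OBn, with OBn para to the chain.
- **Ring order:** A (step 3), then C (step 8); ring B is bought with the alkyne. The tertiary alcohol comes from a Mukaiyama hydration placed before the first hydrogenolysis.

Key step: step 3

Remark: the target has no stereocentre. The two chiral transient species (the vinylcyclobutenone of step 3 and the epoxide of step 9) are racemic and lose their stereocentres in the same flask.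

## Route

Step 1
Reactants: 1 3-ethoxycyclobut-2-en-1-one; 2 benzyl alcohol
Product: 3 3-(benzyloxy)cyclobut-2-en-1-one
Conditions: BnOH (2 equiv), CSA (5 mol%), 5 Å MS, CH2Cl2, rt; Et3N quench
Reagents that add atoms: none
Why: Acid-catalysed transetherification of a vinylogous ester (BnOH adds to C3 of the O-protonated enone, EtOH leaves) is the same addition–elimination by which 3-alkoxycyclobutenones are hydrolysed and squarate esters exchange alkoxy groups; the sieves take up ethanol to pull the equilibrium, and the temperature stays far below that of ring opening, so no ketene forms for the alcohol to trap.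

Step 2
Reactants: 4 ethyl 4-methylpent-4-enoate
Product: 7 triisopropyl[(5-methylhex-5-en-1-yn-1-yl)oxy]silane, via lithium dibromoenolate 5 (not isolated), via lithium ynolate 6 (not isolated)
Conditions: CH2Br2, LiTMP (2.2 equiv), THF, −78 °C; n-BuLi, −78 °C to rt; TIPSOTf, −78 to 0 °C; pentane extraction, Et3N-deactivated silica
Reagents that add atoms: dibromomethane BrCBr; triisopropylsilyl trifluoromethanesulfonate CC(C)[Si](OS(=O)(=O)C(F)(F)F)(C(C)C)C(C)C
Why: Kowalski ester homologation stopped at the ynolate: LiCHBr2 acylation and deprotonation give enolate 5, bromine–lithium exchange gives a carbenoid whose alkyl group shifts 1,2 with loss of LiBr to give ynolate 6 (the CH2Br2 carbon becomes the chain-bearing alkyne carbon, the ester carbonyl carbon the oxygen-bearing one), and the bulky silyl electrophile reacts at oxygen rather than carbon; the unactivated alkene is inert to these bases at low temperature.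

Step 3
Reactants: 3 3-(benzyloxy)cyclobut-2-en-1-one; 7 triisopropyl[(5-methylhex-5-en-1-yn-1-yl)oxy]silane
Product: 12 5-(benzyloxy)-2-(3-methylbut-3-en-1-yl)-3-[(triisopropylsilyl)oxy]phenol, via vinylketene 8 (not isolated), via vinylcyclobutenone 9 (not isolated), via dienylketene 10 (not isolated), via cyclohexadienone 11 (not isolated)
Conditions: 7 (1.3 equiv), toluene, 80 °C, 3 added over 4 h by syringe pump; then 110 °C
Reagents that add atoms: none
Why: Danheiser benzannulation: near 80 °C cyclobutenone 3 opens reversibly by 4π electrocyclic cleavage of its C1–C4 bond to (1-benzyloxyvinyl)ketene 8, whose ketene C=C adds siloxyalkyne 7 in a [2+2] cycloaddition to give 4-vinylcyclobutenone 9, which forms the C6–C7 and C4a–C5 bonds (phenol carbon taken as C7). A second 4π opening of 9 gives dienylketene 10; only its (3E) isomer, with the ketene and the enol-ether CH2 terminus on the same side, can react on, and because this opening is reversible all material drains through that isomer. Ring A closes by 6π electrocyclisation of 10 (ketene carbon to CH2 terminus, the C7–C8 bond) to dienone 11, which tautomerises irreversibly to phenol 12, so that in sum the alkyne is inserted between C1 and C2 of the four-membered ring. The closest known reaction is this same annulation of 3-alkyl- and 3-arylcyclobutenones with triisopropylsiloxyalkynes to give resorcinol monosilyl ethers; a 3-alkoxy group is a rarer substituent, but in 8 its oxygen is cross-conjugated (it polarises the CH2 terminus, not the ketene), and alkoxy-substituted cyclobutenones are known to open thermally. The selectivity needed is the orientation of the [2+2] step, and the polarisation of 7 secures it: the nucleophilic, alkyl-bearing alkyne carbon attacks the electrophilic ketene carbonyl carbon, so the chain carbon ends between C–OH and C–OSi with OBn para to it. No stereocentre survives (that of 9 is erased), the unactivated 1,1-disubstituted alkene is far less ketenophilic than the ynol ether and cannot compete with the 6π closure, and slow addition of 3 to excess 7 keeps phenol 12 from being acylated by 8.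

Step 4
Reactants: 12 5-(benzyloxy)-2-(3-methylbut-3-en-1-yl)-3-[(triisopropylsilyl)oxy]phenol
Product: 13 {[5-(benzyloxy)-2-(3-methylbut-3-en-1-yl)-1,3-phenylene]bis(oxy)}bis(triisopropylsilane)
Conditions: TIPSCl, imidazole, DMAP (cat.), DMF, rt to 40 °C
Reagents that add atoms: triisopropylsilyl chloride CC(C)[Si](Cl)(C(C)C)C(C)C
Why: Standard imidazole-promoted silylation of a phenol makes the two oxygens flanking the chain identical, so ring A becomes symmetric about the C6···C8a axis and both positions ortho to OBn become equivalent; it comes before the hydration so that no free electron-rich phenol meets cobalt and O2 and no phenol can add to the alkene.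

Step 5
Reactants: 13 {[5-(benzyloxy)-2-(3-methylbut-3-en-1-yl)-1,3-phenylene]bis(oxy)}bis(triisopropylsilane)
Product: 14 4-{4-(benzyloxy)-2,6-bis[(triisopropylsilyl)oxy]phenyl}-2-methylbutan-2-ol
Conditions: Co(acac)2 (10 mol%), PhSiH3, O2 (1 atm), THF, rt
Reagents that add atoms: dioxygen O=O
Why: Mukaiyama hydration: a cobalt hydride transfers a hydrogen atom to the terminal CH2, giving the tertiary radical (Markovnikov), O2 traps it and the silane reduces the peroxide to the alcohol; aryl silyl and benzyl ethers are inert, and the step must precede every hydrogenolysis, which would otherwise saturate the alkene.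

Step 6
Reactants: 14 4-{4-(benzyloxy)-2,6-bis[(triisopropylsilyl)oxy]phenyl}-2-methylbutan-2-ol
Product: 15 4-(3-hydroxy-3-methylbutyl)-3,5-bis[(triisopropylsilyl)oxy]phenol
Conditions: H2 (1 atm), 10% Pd/C, EtOAc–EtOH, rt
Reagents that add atoms: none
Why: Catalytic hydrogenolysis of the aryl benzyl ether is orthogonal to aryl silyl ethers and to a non-benzylic tertiary alcohol, so it frees only the oxygen para to the chain (future O1).

Step 7
Reactants: 15 4-(3-hydroxy-3-methylbutyl)-3,5-bis[(triisopropylsilyl)oxy]phenol
Product: 16 4-(3-hydroxy-3-methylbutyl)-2-iodo-3,5-bis[(triisopropylsilyl)oxy]phenol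
Conditions: NIS (1.0 equiv), CH2Cl2, −20 to 0 °C, dark
Reagents that add atoms: N-iodosuccinimide O=C1CCC(=O)N1I
Why: Electrophilic aromatic iodination ortho to a free phenol: the para position carries the chain and the two ortho positions are equivalent, so only one mono-iodide can form, and one equivalent of NIS at low temperature plus the bulk of the neighbouring silyl ether hold back a second iodination.

Step 8
Reactants: 16 4-(3-hydroxy-3-methylbutyl)-2-iodo-3,5-bis[(triisopropylsilyl)oxy]phenol; 17 1-(benzyloxy)-4-ethynylbenzene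
Product: 20 2-[4-(benzyloxy)phenyl]-6-(3-hydroxy-3-methylbutyl)-5,7-bis[(triisopropylsilyl)oxy]-4H-chromen-4-one, via ynone 18 (not isolated), via enaminone 19 (not isolated)
Conditions: PdCl2(dppf) (5 mol%), CO (20 bar), Et2NH, 100 °C
Reagents that add atoms: carbon monoxide [C-]#[O+]
Why: Palladium-catalysed carbonylative annulation of an o-iodophenol with a terminal alkyne (copper-free carbonylative Sonogashira-type coupling, then cyclisation): zerovalent palladium inserts into the C–I bond, the electron-rich aryl group migrates readily to CO, the acylpalladium species is alkynylated to ynone 18, and diethylamine adds to give enaminone 19, in which O1 displaces the amine at C2 by a six-membered addition–elimination, so the flavone forms rather than the 5-exo aurone; leaving out copper and keeping up the CO pressure suppress direct alkynylation.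

Step 9
Reactants: 20 2-[4-(benzyloxy)phenyl]-6-(3-hydroxy-3-methylbutyl)-5,7-bis[(triisopropylsilyl)oxy]-4H-chromen-4-one
Product: 22 2-[4-(benzyloxy)phenyl]-3-hydroxy-6-(3-hydroxy-3-methylbutyl)-5,7-bis[(triisopropylsilyl)oxy]-4H-chromen-4-one, via epoxide 21 (not isolated)
Conditions: DMDO (acetone solution, excess), CH2Cl2, 0 °C to rt; then p-TsOH·H2O (cat.), CH2Cl2, rt
Reagents that add atoms: dimethyldioxirane CC1(C)OO1
Why: Neutral dimethyldioxirane epoxidation of the C2=C3 bond, then acid-catalysed opening of epoxide 21 at C2 (cation stabilised by O1 and the aryl group) with loss of H3, is the established flavone-to-flavonol oxidation; silyl ethers, the benzyl ether and the tertiary alcohol tolerate the reagent at this temperature, and with O5 and O7 silylated the trace of acid cannot close a chroman.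

Step 10
Reactants: 22 2-[4-(benzyloxy)phenyl]-3-hydroxy-6-(3-hydroxy-3-methylbutyl)-5,7-bis[(triisopropylsilyl)oxy]-4H-chromen-4-one
Product: 23 2-[4-(benzyloxy)phenyl]-3,5,7-trihydroxy-6-(3-hydroxy-3-methylbutyl)-4H-chromen-4-one
Conditions: TBAF (2.5 equiv), AcOH (2.5 equiv), THF, 0 °C
Reagents that add atoms: none
Why: Fluoride cleavage of aryl silyl ethers, buffered with acetic acid so that the base- and air-sensitive flavonol never sits as a polyphenoxide; avoiding strong acid keeps the tertiary alcohol from cyclising onto O5 or O7 to a 2,2-dimethylchroman, and the remaining benzyl ether leaves the product lipophilic enough to be freed from ammonium salts.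

Step 11
Reactants: 23 2-[4-(benzyloxy)phenyl]-3,5,7-trihydroxy-6-(3-hydroxy-3-methylbutyl)-4H-chromen-4-one
Product: 24 3,5,7-trihydroxy-6-(3-hydroxy-3-methylbutyl)-2-(4-hydroxyphenyl)-4H-chromen-4-one (target)
Conditions: H2 (1 atm), 10% Pd/C, THF–MeOH, rt
Reagents that add atoms: none
Why: Neutral catalytic hydrogenolysis of the last benzyl ether; the tetrasubstituted conjugated C2=C3 bond of a flavonol and the non-benzylic tertiary alcohol are not reduced at 1 atm, and the polar product needs only filtration and evaporation.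

## Compound list

1 | 3-ethoxycyclobut-2-en-1-one | CCOC1=CC(=O)C1 | starting material
2 | benzyl alcohol | OCc1ccccc1 | starting material
3 | 3-(benzyloxy)cyclobut-2-en-1-one | O=C1CC(OCc2ccccc2)=C1 | intermediate
4 | ethyl 4-methylpent-4-enoate | CCOC(=O)CCC(C)=C | starting material
5 | lithium 1,1-dibromo-5-methylhexa-1,5-dien-2-olate (formed in the flask) | [Li+].[O-]C(CCC(C)=C)=C(Br)Br | intermediate
6 | lithium 5-methylhex-5-en-1-yn-1-olate (formed in the flask) | [Li+].[O-]C#CCCC(C)=C | intermediate
7 | triisopropyl[(5-methylhex-5-en-1-yn-1-yl)oxy]silane | C=C(C)CCC#CO[Si](C(C)C)(C(C)C)C(C)C | intermediate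
8 | 3-(benzyloxy)buta-1,3-dien-1-one, the (1-benzyloxyvinyl)ketene (formed in the flask) | C=C(OCc1ccccc1)C=C=O | intermediate
9 | 4-[1-(benzyloxy)vinyl]-2-(3-methylbut-3-en-1-yl)-3-[(triisopropylsilyl)oxy]cyclobut-2-en-1-one, racemic (formed in the flask) | O=C1C(CCC(C)=C)=C(O[Si](C(C)C)(C(C)C)C(C)C)C1C(=C)OCc1ccccc1 | intermediate
10 | (3E)-5-(benzyloxy)-2-(3-methylbut-3-en-1-yl)-3-[(triisopropylsilyl)oxy]hexa-1,3,5-trien-1-one (formed in the flask) | O=C=C(CCC(C)=C)/C(O[Si](C(C)C)(C(C)C)C(C)C)=C\C(=C)OCc1ccccc1 | intermediate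
11 | 5-(benzyloxy)-2-(3-methylbut-3-en-1-yl)-3-[(triisopropylsilyl)oxy]cyclohexa-2,4-dien-1-one (formed in the flask) | O=C1CC(OCc2ccccc2)=CC(O[Si](C(C)C)(C(C)C)C(C)C)=C1CCC(C)=C | intermediate
12 | 5-(benzyloxy)-2-(3-methylbut-3-en-1-yl)-3-[(triisopropylsilyl)oxy]phenol | Oc1cc(OCc2ccccc2)cc(O[Si](C(C)C)(C(C)C)C(C)C)c1CCC(C)=C | intermediate
13 | {[5-(benzyloxy)-2-(3-methylbut-3-en-1-yl)-1,3-phenylene]bis(oxy)}bis(triisopropylsilane) | C=C(C)CCc1c(O[Si](C(C)C)(C(C)C)C(C)C)cc(OCc2ccccc2)cc1O[Si](C(C)C)(C(C)C)C(C)C | intermediate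
14 | 4-{4-(benzyloxy)-2,6-bis[(triisopropylsilyl)oxy]phenyl}-2-methylbutan-2-ol | CC(C)(O)CCc1c(O[Si](C(C)C)(C(C)C)C(C)C)cc(OCc2ccccc2)cc1O[Si](C(C)C)(C(C)C)C(C)C | intermediate
15 | 4-(3-hydroxy-3-methylbutyl)-3,5-bis[(triisopropylsilyl)oxy]phenol | CC(C)(O)CCc1c(O[Si](C(C)C)(C(C)C)C(C)C)cc(O)cc1O[Si](C(C)C)(C(C)C)C(C)C | intermediate
16 | 4-(3-hydroxy-3-methylbutyl)-2-iodo-3,5-bis[(triisopropylsilyl)oxy]phenol | CC(C)(O)CCc1c(O[Si](C(C)C)(C(C)C)C(C)C)cc(O)c(I)c1O[Si](C(C)C)(C(C)C)C(C)C | intermediate
17 | 1-(benzyloxy)-4-ethynylbenzene | C#Cc1ccc(OCc2ccccc2)cc1 | starting material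
18 | 3-[4-(benzyloxy)phenyl]-1-{6-hydroxy-3-(3-hydroxy-3-methylbutyl)-2,4-bis[(triisopropylsilyl)oxy]phenyl}prop-2-yn-1-one (formed in the flask) | CC(C)(O)CCc1c(O[Si](C(C)C)(C(C)C)C(C)C)cc(O)c(C(=O)C#Cc2ccc(OCc3ccccc3)cc2)c1O[Si](C(C)C)(C(C)C)C(C)C | intermediate
19 | (E)-3-[4-(benzyloxy)phenyl]-3-(diethylamino)-1-{6-hydroxy-3-(3-hydroxy-3-methylbutyl)-2,4-bis[(triisopropylsilyl)oxy]phenyl}prop-2-en-1-one (formed in the flask) | CC(C)(O)CCc1c(O[Si](C(C)C)(C(C)C)C(C)C)cc(O)c(C(=O)/C=C(/N(CC)CC)c2ccc(OCc3ccccc3)cc2)c1O[Si](C(C)C)(C(C)C)C(C)C | intermediate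
20 | 2-[4-(benzyloxy)phenyl]-6-(3-hydroxy-3-methylbutyl)-5,7-bis[(triisopropylsilyl)oxy]-4H-chromen-4-one | CC(C)(O)CCc1c(O[Si](C(C)C)(C(C)C)C(C)C)cc2oc(-c3ccc(OCc4ccccc4)cc3)cc(=O)c2c1O[Si](C(C)C)(C(C)C)C(C)C | intermediate
21 | 2,3-epoxide of 20 (cis-fused oxirane on ring C, racemic, one enantiomer drawn; formed in the flask) | O=C1[C@H]2O[C@@]2(c3ccc(OCc4ccccc4)cc3)Oc3cc(O[Si](C(C)C)(C(C)C)C(C)C)c(CCC(C)(C)O)c(O[Si](C(C)C)(C(C)C)C(C)C)c13 | intermediate
22 | 2-[4-(benzyloxy)phenyl]-3-hydroxy-6-(3-hydroxy-3-methylbutyl)-5,7-bis[(triisopropylsilyl)oxy]-4H-chromen-4-one | CC(C)(O)CCc1c(O[Si](C(C)C)(C(C)C)C(C)C)cc2oc(-c3ccc(OCc4ccccc4)cc3)c(O)c(=O)c2c1O[Si](C(C)C)(C(C)C)C(C)C | intermediate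
23 | 2-[4-(benzyloxy)phenyl]-3,5,7-trihydroxy-6-(3-hydroxy-3-methylbutyl)-4H-chromen-4-one | CC(C)(O)CCc1c(O)cc2oc(-c3ccc(OCc4ccccc4)cc3)c(O)c(=O)c2c1O | intermediate
24 | 3,5,7-trihydroxy-6-(3-hydroxy-3-methylbutyl)-2-(4-hydroxyphenyl)-4H-chromen-4-one | CC(C)(O)CCc1c(O)cc2oc(-c3ccc(O)cc3)c(O)c(=O)c2c1O | target

## Step count

Total step count: 11.
Longest linear sequence: 10 (step 1 or step 2, then steps 3 to 11).

## Steps most likely to fail

**First risk, step 3 (key step).**
- The vinylogous-ester stabilisation of 3 may slow the first ring opening so much that the ynol ether is lost by thermal silyl shift before it is consumed.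
- The alkoxyvinylketene may condense with itself.
- The ketene may acylate the product phenol.

The fallback takes ring A from the aromatic pool instead of building it. It sets out from benzyl alcohol 2 and comes back to the route at 15.
- Mitsunobu coupling of 2 (PPh3, DIAD, THF, 0 °C) with commercial 2,4,6-trihydroxybenzaldehyde should occur at the para hydroxyl, the most acidic one and the only one too remote from the formyl group to hydrogen-bond to it, giving 4-(benzyloxy)-2,6-dihydroxybenzaldehyde F1. Here the formyl carbon marks the first chain carbon on C6 and the para oxygen is the future O1.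
- Double silylation (TIPSOTf, 2,6-lutidine, CH2Cl2) should give 4-(benzyloxy)-2,6-bis[(triisopropylsilyl)oxy]benzaldehyde F2.
- Wittig olefination with Ph3P=CHC(O)CH3 in refluxing toluene should give (E)-4-{4-(benzyloxy)-2,6-bis[(triisopropylsilyl)oxy]phenyl}but-3-en-2-one F3.
- Hydrogenation over Pd/C saturates the alkene and removes the benzyl group in one operation, giving 4-{4-hydroxy-2,6-bis[(triisopropylsilyl)oxy]phenyl}butan-2-one F4.
- MeMgBr (3 equiv, THF, 0 °C) then adds to the ketone to give 15.

**Second risk, step 8.**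
- Oxidative addition and CO insertion may be slow at a C–I bond that is electron-rich and flanked on both sides.
- Alkynylation may occur without CO uptake and be followed by five-membered ring closure.
- Diethylamine may capture the acylpalladium species.
- The silyl ether peri to the new carbonyl may be lost.

The fallback forms the C4a–C4 bond without palladium. It sets out from phenol 15 (the iodination is skipped) and comes back at ynone 18, now isolated, and from there at 20.
- Casnati–Skattebøl ortho-formylation (MgCl2, Et3N, paraformaldehyde, MeCN, reflux) should give 2-hydroxy-5-(3-hydroxy-3-methylbutyl)-4,6-bis[(triisopropylsilyl)oxy]benzaldehyde F5.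
- The lithium acetylide of 17 (n-BuLi, THF, −78 °C, 3.5 equiv to cover the two acidic OH groups) should add to give racemic 2-{3-[4-(benzyloxy)phenyl]-1-hydroxyprop-2-yn-1-yl}-4-(3-hydroxy-3-methylbutyl)-3,5-bis[(triisopropylsilyl)oxy]phenol F6.
- MnO2 in CH2Cl2 oxidises the benzylic, propargylic alcohol to 18.
- Warming 18 with Et2NH in EtOH closes ring C through 19 to give 20.

**Third risk, step 1.**
- The alkoxy exchange may stall at equilibrium.
- The alcohol may attack the strained ring carbonyl, cleaving the ring C–C bond to open-chain acetoacetate-type esters.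

The fallback replaces the reversible exchange with an irreversible O-alkylation. It sets out from 1 and comes back at 3.
- Hydrolysis with dilute aqueous HCl at rt gives cyclobutane-1,3-dione F7, present largely as its strongly acidic enol.
- Mitsunobu O-benzylation of F7 with 2 (PPh3, DIAD, THF, 0 °C), as is usual for cyclic vinylogous acids, gives 3.

## Further compounds

F1 | step 3 | 4-(benzyloxy)-2,6-dihydroxybenzaldehyde | O=Cc1c(O)cc(OCc2ccccc2)cc1O
F2 | step 3 | 4-(benzyloxy)-2,6-bis[(triisopropylsilyl)oxy]benzaldehyde | O=Cc1c(O[Si](C(C)C)(C(C)C)C(C)C)cc(OCc2ccccc2)cc1O[Si](C(C)C)(C(C)C)C(C)C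
F3 | step 3 | (E)-4-{4-(benzyloxy)-2,6-bis[(triisopropylsilyl)oxy]phenyl}but-3-en-2-one | CC(=O)/C=C/c1c(O[Si](C(C)C)(C(C)C)C(C)C)cc(OCc2ccccc2)cc1O[Si](C(C)C)(C(C)C)C(C)C
F4 | step 3 | 4-{4-hydroxy-2,6-bis[(triisopropylsilyl)oxy]phenyl}butan-2-one | CC(=O)CCc1c(O[Si](C(C)C)(C(C)C)C(C)C)cc(O)cc1O[Si](C(C)C)(C(C)C)C(C)C
F5 | step 8 | 2-hydroxy-5-(3-hydroxy-3-methylbutyl)-4,6-bis[(triisopropylsilyl)oxy]benzaldehyde | CC(C)(O)CCc1c(O[Si](C(C)C)(C(C)C)C(C)C)cc(O)c(C=O)c1O[Si](C(C)C)(C(C)C)C(C)C
F6 | step 8 | 2-{3-[4-(benzyloxy)phenyl]-1-hydroxyprop-2-yn-1-yl}-4-(3-hydroxy-3-methylbutyl)-3,5-bis[(triisopropylsilyl)oxy]phenol (racemic) | CC(C)(O)CCc1c(O[Si](C(C)C)(C(C)C)C(C)C)cc(O)c(C(O)C#Cc2ccc(OCc3ccccc3)cc2)c1O[Si](C(C)C)(C(C)C)C(C)C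
F7 | step 1 | cyclobutane-1,3-dione | O=C1CC(=O)C1
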